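**Plan**

- The target is the achiral flavone 2-(2,5-dimethoxyphenyl)-5,6,8-trimethoxy-4H-chromen-4-one. Its C3 is a lone CH between C2 (which carries ring B and O1) and the carbonyl carbon C4, so it can be added last as a single carbon.
- Retrosynthesis: C3–H comes from C3–Br. C3 is then excised by cutting C2–C3 and C3–C4, which contracts ring C to the furan ring of a 2-aryl-3-siloxybenzofuran and returns the carbon to bromoform.
- The benzofuranone is cut at the aryl–carbonyl bond (Friedel–Crafts) and at the ether O–CH bond (Williamson). This leads to 2,4,5-trimethoxyphenol (from the aldehyde by Baeyer–Villiger oxidation) and an α-bromo ester (from the arylacetic acid).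
- Forward: rings A and B are bought. The ether link is made, the furanone ring closes at the only free ortho carbon, the enol is silylated, dibromocarbene enlarges the furan to ring C, and the bromine is removed.
- Stereochemistry: the target has none. The single stereocentre of the intermediates is racemic and disappears on enol silylation.

Key step: step 8

Remark: every chiral intermediate is racemic, which is immaterial for an achiral target. The 2-arylbenzofuranone and its silyl enol ether are handled under argon because such enols autoxidise.

**Route**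

Step 1
Reactants: 1 2,4,5-trimethoxybenzaldehyde
Product: 3 2,4,5-trimethoxyphenol, via 2,4,5-trimethoxyphenyl formate 2 (not isolated)
Conditions: mCPBA, CH2Cl2, 0 °C to rt; aq. NaHCO3 wash; then K2CO3 (cat.), MeOH, rt, argon
Reagents that add atoms: 3-chloroperoxybenzoic acid (mCPBA), O=C(OO)c1cccc(Cl)c1
Why: Baeyer–Villiger (Dakin-type) oxidation, in which the electron-rich aryl group migrates to oxygen in the Criegee adduct to give the aryl formate, which mild methanolysis cleaves only after the peracid has been removed from the oxidation-sensitive phenol.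

Step 2
Reactants: 4 (2,5-dimethoxyphenyl)acetic acid
Product: 5 methyl (2,5-dimethoxyphenyl)acetate
Conditions: MeOH, H2SO4 (cat.), reflux
Reagents that add atoms: methanol, CO
Why: Fischer esterification of an unhindered arylacetic acid, driven to completion by the excess of methanol.

Step 3
Reactants: 5 methyl (2,5-dimethoxyphenyl)acetate
Product: 7 racemic methyl bromo(2,5-dimethoxyphenyl)acetate, via silyl ketene acetal 6 (not isolated)
Conditions: LiHMDS, TMSCl, THF, −78 °C; then NBS, −78 °C to 0 °C
Reagents that add atoms: N-bromosuccinimide, O=C1CCC(=O)N1Br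
Why: α-Bromination of an ester through its silyl ketene acetal, which at −78 °C is far more nucleophilic towards NBS than the dimethoxyarene, so bromine should enter only at the benzylic α-carbon; the new stereocentre forms racemic and needs no control.

Step 4
Reactants: 3 2,4,5-trimethoxyphenol; 7 racemic methyl bromo(2,5-dimethoxyphenyl)acetate
Product: 8 racemic methyl (2,5-dimethoxyphenyl)(2,4,5-trimethoxyphenoxy)acetate
Conditions: K2CO3, acetone, reflux, argon
Reagents that add atoms: none
Why: Williamson ether synthesis, the phenoxide displacing bromide by SN2 at a carbon activated by both the ester and the aryl group and lacking β-hydrogens, so elimination cannot compete.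

Step 5
Reactants: 8 racemic methyl (2,5-dimethoxyphenyl)(2,4,5-trimethoxyphenoxy)acetate
Product: 9 racemic (2,5-dimethoxyphenyl)(2,4,5-trimethoxyphenoxy)acetic acid
Conditions: LiOH·H2O, THF/MeOH/H2O, rt; then 1 M HCl to pH 2
Reagents that add atoms: lithium hydroxide, [Li+].[OH-]
Why: Saponification of a methyl ester by hydroxide (acyl–oxygen cleavage), to which the aryl and alkyl aryl ethers are inert.

Step 6
Reactants: 9 racemic (2,5-dimethoxyphenyl)(2,4,5-trimethoxyphenoxy)acetic acid
Product: 11 racemic 2-(2,5-dimethoxyphenyl)-4,5,7-trimethoxy-1-benzofuran-3(2H)-one, via mixed trifluoroacetic anhydride 10 (not isolated)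
Conditions: TFAA, CH2Cl2/TFA, 0 °C to rt, argon; degassed aq. NaHCO3 work-up
Reagents that add atoms: none
Why: Intramolecular Friedel–Crafts acylation through the mixed trifluoroacetic anhydride, in which the acyl carbon can reach only C6 of the phenoxy ring (the single free ortho position, activated by two ortho oxygens), while the absence of a metal Lewis acid spares the peri methoxy group and avoids a free acylium ion that could lose CO.

Step 7
Reactants: 11 racemic 2-(2,5-dimethoxyphenyl)-4,5,7-trimethoxy-1-benzofuran-3(2H)-one
Product: 12 tert-butyl{[2-(2,5-dimethoxyphenyl)-4,5,7-trimethoxy-1-benzofuran-3-yl]oxy}dimethylsilane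
Conditions: TBSOTf, Et3N, CH2Cl2, 0 °C, argon
Reagents that add atoms: tert-butyldimethylsilyl trifluoromethanesulfonate, CC(C)(C)[Si](C)(C)OS(=O)(=O)C(F)(F)F
Why: Soft enolisation and O-silylation with a silyl triflate and an amine base, favoured because the enol is an aromatic 3-hydroxybenzofuran; the C2 stereocentre disappears and the TBS ether is chosen to survive isolation and the alkoxide of the next step.

Step 8
Reactants: 12 tert-butyl{[2-(2,5-dimethoxyphenyl)-4,5,7-trimethoxy-1-benzofuran-3-yl]oxy}dimethylsilane; 13 bromoform
Product: 15 3-bromo-2-(2,5-dimethoxyphenyl)-5,6,8-trimethoxy-4H-chromen-4-one, via dibromocyclopropane adduct 14 (not isolated)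
Conditions: CHBr3, KOtBu, toluene/hexane, −20 °C to rt, argon; then 1 M HCl/THF, rt
Reagents that add atoms: bromoform (13), BrC(Br)Br
Why: Dibromocarbene, formed from 13 by α-elimination with KOtBu, should add as an electrophile to the C2=C3 bond of 12, the only non-benzenoid double bond and one that carries two oxygen donors, to give the cis-fused gem-dibromocyclopropane 14. The bromide lying over the five-membered ring then ionises while the bond shared by the two rings opens in a disrotatory two-electron electrocyclic process (aryl and siloxy groups turning outwards), giving a 3-bromo-4-siloxyflavylium ion whose aromatic benzopyrylium character drives the opening; silicon is lost to bromide, tert-butoxide or the acidic work-up to leave the pyranone. The closest known reaction type is the dihalocarbene ring expansion of cyclic silyl enol ethers to 2-halo-2-cycloalkenones, together with the Ciamician–Dennstedt expansion and the dihalocarbene expansion of benzofurans to 3-halochromenes. Ring C is closed not by cyclisation but by enlargement of the furan ring: the inserted carbon forms C2–C3 and C3–C4 as the old C2–C3 bond of the bicyclo[3.1.0] adduct breaks. No stereocentre is created in 15, the two of 14 being lost on opening. The step needs chemoselectivity for the enol ether over the methoxy-substituted benzene rings, secured by the two oxygen donors on the double bond and the inertness of benzenoid rings to dihalocarbenes, and cleavage of the fusion bond instead of a lateral cyclopropane bond, secured by the ring oxygen and siloxy group that stabilise the two termini of the developing allyl cation.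

Step 9
Reactants: 15 3-bromo-2-(2,5-dimethoxyphenyl)-5,6,8-trimethoxy-4H-chromen-4-one
Product: 16 2-(2,5-dimethoxyphenyl)-5,6,8-trimethoxy-4H-chromen-4-one
Conditions: Pd(OAc)2 (5 mol %), PPh3, HCO2Na, DMF, 80 °C
Reagents that add atoms: none
Why: Palladium-catalysed transfer hydrodehalogenation, in which zerovalent palladium inserts into the C3–Br bond, formate replaces bromide and loses CO2 to give a palladium hydride, and reductive elimination forms C3–H; with no hydrogen gas present the C2=C3 bond and the carbonyl should be left alone.

**Compound list**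

1 | 2,4,5-trimethoxybenzaldehyde | COc1cc(OC)c(C=O)cc1OC | starting material
2 | 2,4,5-trimethoxyphenyl formate (formed in the flask, not isolated) | COc1cc(OC)c(OC=O)cc1OC | intermediate
3 | 2,4,5-trimethoxyphenol | COc1cc(OC)c(O)cc1OC | intermediate
4 | (2,5-dimethoxyphenyl)acetic acid | COc1ccc(OC)c(CC(=O)O)c1 | starting material
5 | methyl (2,5-dimethoxyphenyl)acetate | COC(=O)Cc1cc(OC)ccc1OC | intermediate
6 | {[2-(2,5-dimethoxyphenyl)-1-methoxyethenyl]oxy}trimethylsilane, the silyl ketene acetal of 5 (E/Z mixture, formed in the flask, not isolated) | COC(=Cc1cc(OC)ccc1OC)O[Si](C)(C)C | intermediate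
7 | methyl bromo(2,5-dimethoxyphenyl)acetate (racemic) | COC(=O)C(Br)c1cc(OC)ccc1OC | intermediate
8 | methyl (2,5-dimethoxyphenyl)(2,4,5-trimethoxyphenoxy)acetate (racemic) | COC(=O)C(Oc1cc(OC)c(OC)cc1OC)c1cc(OC)ccc1OC | intermediate
9 | (2,5-dimethoxyphenyl)(2,4,5-trimethoxyphenoxy)acetic acid (racemic) | OC(=O)C(Oc1cc(OC)c(OC)cc1OC)c1cc(OC)ccc1OC | intermediate
10 | (2,5-dimethoxyphenyl)(2,4,5-trimethoxyphenoxy)acetic trifluoroacetic anhydride (racemic, formed in the flask, not isolated) | O=C(OC(=O)C(F)(F)F)C(Oc1cc(OC)c(OC)cc1OC)c1cc(OC)ccc1OC | intermediate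
11 | 2-(2,5-dimethoxyphenyl)-4,5,7-trimethoxy-1-benzofuran-3(2H)-one (racemic, in equilibrium with its enol) | COc1ccc(OC)c(C2Oc3c(OC)cc(OC)c(OC)c3C2=O)c1 | intermediate
12 | tert-butyl{[2-(2,5-dimethoxyphenyl)-4,5,7-trimethoxy-1-benzofuran-3-yl]oxy}dimethylsilane | COc1ccc(OC)c(-c2oc3c(OC)cc(OC)c(OC)c3c2O[Si](C)(C)C(C)(C)C)c1 | intermediate
13 | bromoform | BrC(Br)Br | starting material
14 | 1,1-dibromo-6b-[(tert-butyldimethylsilyl)oxy]-1a-(2,5-dimethoxyphenyl)-3,5,6-trimethoxy-1a,6b-dihydro-1H-cyclopropa[b][1]benzofuran (racemic, ring fusion necessarily cis, formed in the flask, not isolated) | COc1ccc(OC)c(C23Oc4c(OC)cc(OC)c(OC)c4C2(O[Si](C)(C)C(C)(C)C)C3(Br)Br)c1 | intermediate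
15 | 3-bromo-2-(2,5-dimethoxyphenyl)-5,6,8-trimethoxy-4H-chromen-4-one | COc1ccc(OC)c(-c2oc3c(OC)cc(OC)c(OC)c3c(=O)c2Br)c1 | intermediate
16 | 2-(2,5-dimethoxyphenyl)-5,6,8-trimethoxy-4H-chromen-4-one | COc1ccc(OC)c(-c2cc(=O)c3c(OC)c(OC)cc(OC)c3o2)c1 | target

**Step count**

Total steps: 9. Longest linear sequence: 8 steps (from 4 through steps 2 to 9); the branch from 1 contributes one step before the union in step 4.

**Steps most likely to fail**

Step 8. tert-Butoxide may strip the silyl group before the carbene has added, the carbene may add only slowly to the hindered tetrasubstituted double bond, or the flavylium intermediate may be diverted by nucleophiles. The fallback sets out from 12 and comes back at 16, so that step 9 is no longer needed. It keeps the one-carbon insertion but uses a zinc carbenoid and an oxidative ring opening. Cyclopropanation of 12 with Et2Zn and CH2I2 in CH2Cl2 (Furukawa variant of the Simmons–Smith reaction) should give the siloxycyclopropane 6b-[(tert-butyldimethylsilyl)oxy]-1a-(2,5-dimethoxyphenyl)-3,5,6-trimethoxy-1a,6b-dihydro-1H-cyclopropa[b][1]benzofuran F1. Treatment with FeCl3 in DMF at 0 °C (Ito–Saegusa ring expansion) should cleave the fusion bond to a ring-enlarged C2 radical stabilised by O1 and ring B, which takes up chlorine to give 2-chloro-2-(2,5-dimethoxyphenyl)-5,6,8-trimethoxy-2,3-dihydro-4H-chromen-4-one F2. Sodium acetate in methanol then removes HCl from this α-chloro ether to give 16.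

Step 6. The activated acid may lose carbon monoxide through an α-aryloxybenzyl cation, the ring may be acylated too slowly, or the product may autoxidise at C2 during work-up. The fallback sets out from 3 and 4 and comes back at 11, and it reverses the order of bond formation. Ortho-acylation of phenol 3 with acid 4 in BF3·OEt2 at 80 °C should give the deoxybenzoin 2-(2,5-dimethoxyphenyl)-1-(2-hydroxy-3,5,6-trimethoxyphenyl)ethan-1-one F3. α-Bromination with CuBr2 in EtOAc/CHCl3 at reflux should give 2-bromo-2-(2,5-dimethoxyphenyl)-1-(2-hydroxy-3,5,6-trimethoxyphenyl)ethan-1-one F4. Sodium acetate in ethanol then closes the O–C2 bond by intramolecular displacement to give 11.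

Step 3. Bromine may attack the electron-rich dimethoxybenzene ring, or the bromo ester may be alkylated by unreacted enolate. The fallback sets out from 5 and comes back at 8, so that 7 and the SN2 step are bypassed. Diazo transfer to 5 with 4-acetamidobenzenesulfonyl azide and DBU in MeCN should give methyl diazo(2,5-dimethoxyphenyl)acetate F5. O–H insertion of its rhodium carbenoid into phenol 3 (Rh2(OAc)4 catalyst, CH2Cl2, rt) then forms the aryl ether bond of 8 with loss of dinitrogen.

**Further compounds**

F1 | step 8 | 6b-[(tert-butyldimethylsilyl)oxy]-1a-(2,5-dimethoxyphenyl)-3,5,6-trimethoxy-1a,6b-dihydro-1H-cyclopropa[b][1]benzofuran (racemic, cis-fused) | COc1ccc(OC)c(C23CC2(O[Si](C)(C)C(C)(C)C)c2c(OC)c(OC)cc(OC)c2O3)c1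
F2 | step 8 | 2-chloro-2-(2,5-dimethoxyphenyl)-5,6,8-trimethoxy-2,3-dihydro-4H-chromen-4-one (racemic) | COc1ccc(OC)c(C2(Cl)CC(=O)c3c(OC)c(OC)cc(OC)c3O2)c1
F3 | step 6 | 2-(2,5-dimethoxyphenyl)-1-(2-hydroxy-3,5,6-trimethoxyphenyl)ethan-1-one | COc1ccc(OC)c(CC(=O)c2c(O)c(OC)cc(OC)c2OC)c1
F4 | step 6 | 2-bromo-2-(2,5-dimethoxyphenyl)-1-(2-hydroxy-3,5,6-trimethoxyphenyl)ethan-1-one (racemic) | COc1ccc(OC)c(C(Br)C(=O)c2c(O)c(OC)cc(OC)c2OC)c1
F5 | step 3 | methyl diazo(2,5-dimethoxyphenyl)acetate | COC(=O)C(=[N+]=[N-])c1cc(OC)ccc1OC
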